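**Plan**

- Retrosynthetic cuts, in order: the tert-butyl carbonate on the phenol oxygen; the C11'–C12' sp3–sp3 bond of the nonadecyl chain (anodic decarboxylative cross-coupling); the ester C–O bond between the propanoyl carbon and O–C1'.
- Enabling feature: the group on the ester oxygen is an unbranched chain of nineteen unfunctionalised sp3 carbons (O–C1' to C19'). Its C11'–C12' bond joins two primary carbons, so it can be made from two unstabilised primary radicals. C1'–C11' come from 12-hydroxydodecanoic acid and C12'–C19' from nonanoic acid, each acid giving up its carboxyl carbon as CO2.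
- Forward order of chain assembly: phenol of phloretic acid masked as the electron-poor O-Boc carbonate; ester C–O bond to benzyl 12-hydroxydodecanoate; benzyl ester removed; anodic C–C bond to the octyl fragment completes C19; phenol set free.
- Rings: the only ring, the benzene ring, is bought in phloretic acid; no ring is formed.
- Stereochemistry: the target has no stereocentre and no stereogenic double bond, so nothing is set.

Key step: step 5

Remark: primed locants count the nonadecyl carbons from the oxygen-bearing C1' to the methyl C19'; compounds 1, 3 and 7 are taken to be commercial.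

**Route**

Step 1
Reactants: 1 3-(4-hydroxyphenyl)propanoic acid (phloretic acid)
Product: 2 3-[4-(tert-butoxycarbonyloxy)phenyl]propanoic acid
Conditions: Boc2O (1.5 equiv), K2CO3 (2.5 equiv), H2O/iPrOH 1:1, 0 °C to rt; then cold 1 M HCl to pH 3
Reagents that add atoms: di-tert-butyl dicarbonate, CC(C)(C)OC(=O)OC(=O)OC(C)(C)C
Why: Schotten–Baumann-type O-acylation of the phenoxide by Boc2O in aqueous carbonate should give the aryl carbonate selectively, because the carboxylate cannot be lastingly acylated in water and the mild base spares the new carbonate, as in the known N,O-bis-Boc protection of tyrosine.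

Step 2
Reactants: 3 12-hydroxydodecanoic acid
Product: 4 benzyl 12-hydroxydodecanoate
Conditions: BnBr (1.1 equiv), K2CO3 (1.1 equiv), DMF, rt
Reagents that add atoms: benzyl bromide, BrCc1ccccc1
Why: SN2 O-alkylation of the potassium carboxylate by benzyl bromide should be clean, since carbonate does not deprotonate the aliphatic hydroxyl, which therefore stays free.

Step 3
Reactants: 2 3-[4-(tert-butoxycarbonyloxy)phenyl]propanoic acid; 4 benzyl 12-hydroxydodecanoate
Product: 5 benzyl 12-{3-[4-(tert-butoxycarbonyloxy)phenyl]propanoyloxy}dodecanoate
Conditions: DCC (1.1 equiv), DMAP (0.1 equiv), CH2Cl2, 0 °C to rt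
Reagents that add atoms: none
Why: Steglich esterification of an unhindered acid with a primary alcohol is reliable, and the low DMAP loading and low temperature should keep the aryl carbonate from passing its Boc group to the alcohol.

Step 4
Reactants: 5 benzyl 12-{3-[4-(tert-butoxycarbonyloxy)phenyl]propanoyloxy}dodecanoate
Product: 6 12-{3-[4-(tert-butoxycarbonyloxy)phenyl]propanoyloxy}dodecanoic acid
Conditions: H2 (1 atm), 10% Pd/C, EtOAc, rt
Reagents that add atoms: none
Why: Catalytic hydrogenolysis cleaves only the benzylic C–O bond of the benzyl ester; the aryl carbonate, the alkyl ester and the benzene ring are inert at 1 atm and room temperature.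

Step 5
Reactants: 6 12-{3-[4-(tert-butoxycarbonyloxy)phenyl]propanoyloxy}dodecanoic acid; 7 nonanoic acid
Product: 8 nonadecyl 3-[4-(tert-butoxycarbonyloxy)phenyl]propanoate
Conditions: 7 (6 equiv, part of it fed during the run), KOH (5 mol% of total acid), MeOH/MeCN 4:1, Pt anode and Pt cathode, undivided cell, constant current ca. 200 mA cm−2, 35–40 °C, stopped while the electrolyte is still acidic
Reagents that add atoms: none
Why: At the platinum anode, at high current density in weakly acidic methanol, the carboxylates of 6 and 7 are discharged in the adsorbed carboxylate layer, the acyloxy radicals lose CO2, and the 11-(acyloxy)undecyl and octyl radicals combine at the surface to form the C11'–C12' bond while protons are reduced to H2 at the cathode. The closest known reaction type is the crossed Kolbe electrolysis of a carboxylic acid bearing a remote ester with a fatty acid in excess, the classical entry to long-chain esters. No ring closes and no stereocentre is created. Cross-coupling over homocoupling is secured statistically by the several-fold excess of 7, and the two homodimers, hexadecane and the C22 bis(arylpropanoate), differ widely from 8 in polarity and should separate on silica. Carboxylate oxidation should win over arene oxidation because the aryl carbonate lowers the electron density of the ring and the carboxylate film shields the anode, and both radicals are unstabilised primary ones with no heteroatom nearby, which disfavours further oxidation to cations. Feeding 7 keeps the bulk acidic, so that methoxide formed at the cathode never reaches the aryl carbonate or the ester.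

Step 6
Reactants: 8 nonadecyl 3-[4-(tert-butoxycarbonyloxy)phenyl]propanoate
Product: 9 nonadecyl 3-(4-hydroxyphenyl)propanoate
Conditions: TFA/CH2Cl2 1:4, 0 °C to rt
Reagents that add atoms: none
Why: Acidolysis of the tert-butyl carbonate (loss of the tert-butyl cation as isobutene, then decarboxylation of the aryl carbonic acid) should free the phenol, while the primary alkyl ester is stable to anhydrous TFA.

**Compound list**

1 | 3-(4-hydroxyphenyl)propanoic acid (phloretic acid) | OC(=O)CCc1ccc(O)cc1 | starting material
2 | 3-[4-(tert-butoxycarbonyloxy)phenyl]propanoic acid | CC(C)(C)OC(=O)Oc1ccc(CCC(O)=O)cc1 | intermediate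
3 | 12-hydroxydodecanoic acid | OCCCCCCCCCCCC(=O)O | starting material
4 | benzyl 12-hydroxydodecanoate | OCCCCCCCCCCCC(=O)OCc1ccccc1 | intermediate
5 | benzyl 12-{3-[4-(tert-butoxycarbonyloxy)phenyl]propanoyloxy}dodecanoate | CC(C)(C)OC(=O)Oc1ccc(CCC(=O)OCCCCCCCCCCCC(=O)OCc2ccccc2)cc1 | intermediate
6 | 12-{3-[4-(tert-butoxycarbonyloxy)phenyl]propanoyloxy}dodecanoic acid | CC(C)(C)OC(=O)Oc1ccc(CCC(=O)OCCCCCCCCCCCC(O)=O)cc1 | intermediate
7 | nonanoic acid | CCCCCCCCC(=O)O | starting material
8 | nonadecyl 3-[4-(tert-butoxycarbonyloxy)phenyl]propanoate | CCCCCCCCCCCCCCCCCCCOC(=O)CCc1ccc(OC(=O)OC(C)(C)C)cc1 | intermediate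
9 | nonadecyl 3-(4-hydroxyphenyl)propanoate | CCCCCCCCCCCCCCCCCCCOC(=O)CCc1ccc(O)cc1 | target

**Step count and risks**

Total step count: 6. Longest linear sequence: 5 steps (steps 1 or 2, then 3, 4, 5, 6).

Steps most likely to fail:

1. Step 5. Competing anodic oxidation of the aromatic ring, homocoupling that consumes the valuable acid, cation-derived side pathways, methanolysis of the aryl carbonate if the medium turns basic, or fouling of the anode by waxy products could each erode the cross-coupling. The fallback makes the same C11'–C12' bond by a known nickel-catalysed decarboxylative alkyl–alkyl coupling. It sets out from 6, which would be condensed with N-hydroxyphthalimide (DIC, catalytic DMAP, CH2Cl2) to the redox-active ester 1,3-dioxoisoindolin-2-yl 12-{3-[4-(tert-butoxycarbonyloxy)phenyl]propanoyloxy}dodecanoate F1. This ester would then be coupled with dioctylzinc (from octylmagnesium bromide and ZnCl2) under NiCl2·glyme and 2,2'-bipyridine in THF/DMF at room temperature, returning to the route at 8.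

2. Step 1. Hydrolysis of Boc2O may outrun acylation of the phenoxide, the carboxylate may be acylated instead, or the new aryl carbonate may be cleaved by base during the reaction or by acid during the acidification. The fallback masks the acid first and sets out from 1. Alkylation of the carboxylate with benzyl bromide and KHCO3 in DMF would give benzyl 3-(4-hydroxyphenyl)propanoate F2. Boc2O with catalytic DMAP in MeCN would convert it into benzyl 3-[4-(tert-butoxycarbonyloxy)phenyl]propanoate F3. Hydrogenolysis (H2, Pd/C, EtOAc) would then return to the route at 2.

3. Step 3. Transfer of the Boc group from the aryl carbonate to the primary hydroxyl under DMAP catalysis, or rearrangement of the carbodiimide-activated acid to an unreactive N-acylurea, could lower the esterification. The fallback forms the ester bond by a Mitsunobu reaction, which activates the alcohol instead of the acid and needs no acyl-transfer catalyst. It sets out from 2 and 4 (PPh3, diisopropyl azodicarboxylate, THF, 0 °C to rt) and returns to the route at 5; no new compound arises on this path (F0).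

**Further compounds**

F1 | step 5 | 1,3-dioxoisoindolin-2-yl 12-{3-[4-(tert-butoxycarbonyloxy)phenyl]propanoyloxy}dodecanoate | CC(C)(C)OC(=O)Oc1ccc(CCC(=O)OCCCCCCCCCCCC(=O)ON2C(=O)c3ccccc3C2=O)cc1
F2 | step 1 | benzyl 3-(4-hydroxyphenyl)propanoate | O=C(CCc1ccc(O)cc1)OCc1ccccc1
F3 | step 1 | benzyl 3-[4-(tert-butoxycarbonyloxy)phenyl]propanoate | CC(C)(C)OC(=O)Oc1ccc(CCC(=O)OCc2ccccc2)cc1
F0 | step 3 | none | none
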